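A direct plan would carboxylate divarinol A1 to divarinic acid A2, permethylate and saponify part of A2 to 2,4-dimethoxy-6-propylbenzoic acid A3, convert A3 through its acid chloride A4 into the diaroyl peroxide A5, and let A5 aroyloxylate C3–H of unprotected A2. Its weakest steps would be:
(a) the final C–H aroyloxylation, which would have no precedent on a free β-resorcylic acid; the C3/C5 choice would rest on hydrogen bonding alone, O–O homolysis, quinone formation and decarboxylation would compete, half of A5 would be lost as leaving group, and all of this would fall on the most valuable material;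
(b) the peroxide-forming double acylation by the di-ortho-substituted chloride A4, a hindered acylation that would give an energetic peroxide A5 which could be neither purified nor stored;
(c) the run-up from A1 to A3, where a high-temperature carboxylation, exhaustive methylation and a forcing saponification would spend three operations on one carbon and two methyl groups.
No stereocentre or ring closure would be at stake; what would be left to chance is the site of the new C–O bond.

**Plan of the new route.** Retrosynthetically the free acid is masked as a benzyl ester; ring B is then opened at C1–C6 (aldol) and C5–C6 (acylation by a butyryl unit), the C1–carboxyl bond is cut next, and finally the alkyl C–O bond joining the ring A carboxylate to the central carbon of pentane-2,4-dione. Ring A is bought as its 6-methyl acid; ring B arises last, from an open chain that already carries the depside ester. The enabling feature is that O2–C2–C3(O)–C4–O4 of ring B is a pentane-2,4-dione oxygenated at its central carbon, C1 and C5 are its two equivalent methyl carbons, and C6 with its propyl is a single acyl carbon bridging them; the ester C=O of ring A, flanked by OMe and propyl, is shielded from bases and carbanions. The ester site is thus fixed by symmetry before ring B exists: no aryl C–H oxidation, no peroxide, one step to the ring A acid.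

Key step: step 4

Assumption: the three starting materials of the route (the 6-methyl acid of ring A, 3-chloropentane-2,4-dione and N-methoxy-N-methylbutanamide), iodoethane and dibenzyl carbonate are taken as commercial. The open-chain di- and tricarbonyl compounds are drawn as keto forms although they should be largely enolised, so their stereocentres are not defined.

Step 1
Reactants: 1 2,4-dimethoxy-6-methylbenzoic acid
Product: 2 2,4-dimethoxy-6-propylbenzoic acid
Conditions: LiN(i-Pr)2 (2.2 equiv), THF, −78 → 0 °C; EtI (1.2 equiv), −78 °C → rt; 1 M HCl
Reagents that add atoms: iodoethane, CCI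
Why: Lateral (benzylic) deprotonation of the carboxylate salt by LiN(i-Pr)2 should give the carboxylate-stabilised ortho-toluate dianion, which is alkylated on carbon by iodoethane, and the amide base, unlike an alkyllithium, should not metalate C3 between the two methoxy groups.

Step 2
Reactants: 2 2,4-dimethoxy-6-propylbenzoic acid; 3 3-chloropentane-2,4-dione
Product: 4 3-[(2,4-dimethoxy-6-propylbenzoyl)oxy]pentane-2,4-dione
Conditions: KHCO3 (1.1 equiv), DMF, 23 °C; 3 (1.2 equiv), 23 → 45 °C
Reagents that add atoms: none
Why: SN2 displacement of the doubly carbonyl-activated chloride by the carboxylate of 2 formed with KHCO3 (O-alkylation of a carboxylate, the usual esterification of di-ortho-substituted benzoic acids and the usual entry to 2-acyloxy-1,3-dicarbonyl compounds) forms the depside C–O bond at the carboxylate oxygen, away from the hindered carbonyl, and the symmetry of the diketone leaves only one possible site.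

Step 3
Reactants: 4 3-[(2,4-dimethoxy-6-propylbenzoyl)oxy]pentane-2,4-dione
Product: 5 benzyl 4-[(2,4-dimethoxy-6-propylbenzoyl)oxy]-3,5-dioxohexanoate
Conditions: LiN(i-Pr)2 (3.1 equiv), THF, −78 → −20 °C; (BnO)2CO (1.0 equiv), −78 → −30 °C; cold 1 M HCl
Reagents that add atoms: dibenzyl carbonate, O=C(OCc1ccccc1)OCc1ccccc1
Why: β-Diketone dianion chemistry: after enolisation of the acidic C3–H a second equivalent of base removes a methyl proton, the terminal carbanion is C-acylated by the carbonate (Claisen-type carboxylation, as in the preparation of 3,5-dioxohexanoates from pentane-2,4-dione), the third equivalent takes up the more acidic product, and the two methyl groups are equivalent so no regiochemical question arises.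

Step 4
Reactants: 5 benzyl 4-[(2,4-dimethoxy-6-propylbenzoyl)oxy]-3,5-dioxohexanoate; 6 N-methoxy-N-methylbutanamide
Product: 9 benzyl 3-[(2,4-dimethoxy-6-propylbenzoyl)oxy]-2,4-dihydroxy-6-propylbenzoate, via triketo ester 7 (not isolated), via cyclic aldol 8 (not isolated)
Conditions: LiN(i-Pr)2 (3.1 equiv), THF, −78 → 0 °C; 6 (1.2 equiv), −78 → 0 °C; cold 1 M HCl, extract; then K2CO3 (2 equiv), i-PrOH/CH2Cl2, 23 °C; 1 M HCl to pH 2
Reagents that add atoms: none
Why: Threefold deprotonation of 5 (hexanoate numbering: C4–H, then C2–H, then the C6 methyl) should give a trianion whose terminal carbanion, the least stabilised and most nucleophilic site, adds to the N-methoxy-N-methylamide 6 to give a chelated tetrahedral adduct that releases triketo ester 7 only on acidification, so the new 1,3-diketone is never exposed to the strong base (Claisen-type acylation, C5–C6 bond of ring B). Under carbonate the ester-activated carbon (C1 of ring B) then adds to the propyl ketone (C6) in a 6-exo-trig aldol closure to give 8, which loses water on acidification and enolises to the arene 9. The closest known reaction type is the acylation of 3,5-dioxoalkanoate trianions followed by biomimetic aldol cyclisation of the resulting 3,5,7-trioxoalkanoates to 6-alkyl-2,4-dihydroxybenzoates. The stereocentres of 7 and 8 are transient and vanish on aromatisation, so nothing has to be controlled. The step needs aldol closure (C1 to C6) instead of Claisen closure onto the benzyl ester or pyranone formation; the mild carbonate conditions in a non-nucleophilic alcohol and the position of C1, the only doubly activated carbon that reaches a ketone through a six-membered ring, should secure this, and the substitution pattern of 9 is then dictated by chain connectivity alone. The aroyl ester should survive because its carbonyl is flanked by OMe and propyl and because attack of the terminal carbanion on it would be a stereoelectronically disfavoured 5-(enolendo)-exo-trig closure.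

Step 5
Reactants: 9 benzyl 3-[(2,4-dimethoxy-6-propylbenzoyl)oxy]-2,4-dihydroxy-6-propylbenzoate
Product: 10 3-[(2,4-dimethoxy-6-propylbenzoyl)oxy]-2,4-dihydroxy-6-propylbenzoic acid (target)
Conditions: H2 (1 atm), Pd/C (10% Pd on carbon, cat.), EtOAc, 23 °C
Reagents that add atoms: none
Why: Hydrogenolysis of the benzyl ester over Pd/C under neutral conditions should leave the aryl ester, the methyl ethers and both arenes untouched and avoids the acid or base that could cause acyl migration or decarboxylation of the β-resorcylic acid.

**Compound list**
1 | 2,4-dimethoxy-6-methylbenzoic acid | Cc1cc(OC)cc(OC)c1C(=O)O | starting material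
2 | 2,4-dimethoxy-6-propylbenzoic acid | CCCc1cc(OC)cc(OC)c1C(=O)O | intermediate
3 | 3-chloropentane-2,4-dione | CC(=O)C(Cl)C(C)=O | starting material
4 | 3-[(2,4-dimethoxy-6-propylbenzoyl)oxy]pentane-2,4-dione | CC(=O)C(OC(=O)c1c(CCC)cc(OC)cc1OC)C(C)=O | intermediate
5 | benzyl 4-[(2,4-dimethoxy-6-propylbenzoyl)oxy]-3,5-dioxohexanoate (racemic, enolisable) | CC(=O)C(OC(=O)c1c(CCC)cc(OC)cc1OC)C(=O)CC(=O)OCc1ccccc1 | intermediate
6 | N-methoxy-N-methylbutanamide | CCCC(=O)N(C)OC | starting material
7 | benzyl 4-[(2,4-dimethoxy-6-propylbenzoyl)oxy]-3,5,7-trioxodecanoate (racemic, enolisable) | CCCC(=O)CC(=O)C(OC(=O)c1c(CCC)cc(OC)cc1OC)C(=O)CC(=O)OCc1ccccc1 | intermediate (not isolated)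
8 | benzyl 3-[(2,4-dimethoxy-6-propylbenzoyl)oxy]-6-hydroxy-2,4-dioxo-6-propylcyclohexane-1-carboxylate (mixture of stereoisomers, transient) | CCCC1(O)CC(=O)C(OC(=O)c2c(CCC)cc(OC)cc2OC)C(=O)C1C(=O)OCc1ccccc1 | intermediate (not isolated)
9 | benzyl 3-[(2,4-dimethoxy-6-propylbenzoyl)oxy]-2,4-dihydroxy-6-propylbenzoate | CCCc1cc(OC)cc(OC)c1C(=O)Oc1c(O)cc(CCC)c(C(=O)OCc2ccccc2)c1O | intermediate
10 | 3-[(2,4-dimethoxy-6-propylbenzoyl)oxy]-2,4-dihydroxy-6-propylbenzoic acid | CCCc1cc(OC)cc(OC)c1C(=O)Oc1c(O)cc(CCC)c(C(=O)O)c1O | target

**Total step count:** 5. **Longest linear sequence:** 5 steps (1 → 2 → 4 → 5 → 9 → 10).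

**Steps most likely to fail**

Step 4 (key step). The polydeprotonation could be incomplete or unselective. The aroyl group could be transferred from oxygen to a carbanion, to an enolate oxygen or, once ring B is aromatic, to a neighbouring phenolate oxygen. The ring could also close in the Claisen mode onto the benzyl ester or to a pyranone instead of through the aldol. The fallback makes ring B first as a carbocyclic 1,3-dione and attaches the ester oxygen afterwards. It sets out from 2 and comes back to the route at 9. Dibenzyl malonate and (E)-hept-3-en-2-one (BnONa, THF, 65 °C) should give, by Michael addition and Claisen cyclisation, benzyl 2,4-dioxo-6-propylcyclohexane-1-carboxylate F1. Regitz diazo transfer (4-acetamidobenzenesulfonyl azide, Et3N, MeCN) at the only methylene between two carbonyls should give benzyl 3-diazo-2,4-dioxo-6-propylcyclohexane-1-carboxylate F2. O–H insertion of the carbenoid from F2 into acid 2, catalysed by Rh2(OAc)4, should give benzyl 3-[(2,4-dimethoxy-6-propylbenzoyl)oxy]-2,4-dioxo-6-propylcyclohexane-1-carboxylate F3, and dehydrogenation of F3 with DDQ in dioxane should give 9.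

Step 3. Carboxylation could take place at both methyl groups or on an enolate oxygen, and the strongly basic dianion could degrade its own aroyl ester. The fallback assembles the dioxohexanoate chain before the depside ester is introduced. It sets out from 2 and comes back to the route at 5. Benzyl acetoacetate, as its dianion (NaH, then n-BuLi, THF), should be acylated by N-methoxy-N-methylacetamide to benzyl 3,5-dioxohexanoate F4. Diazo transfer (4-acetamidobenzenesulfonyl azide, Et3N) at the most acidic methylene, the one between the two ketones, should give benzyl 4-diazo-3,5-dioxohexanoate F5. O–H insertion into acid 2 catalysed by Rh2(OAc)4 should then give 5.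

Step 2. Displacement at the doubly activated secondary chloride by the hindered carboxylate could be slow, so that enolisation and self-condensation of the chloro diketone take over. The fallback replaces nucleophilic substitution by carbenoid insertion. It sets out from 2 and comes back to the route at 4. Pentane-2,4-dione should give, by diazo transfer, 3-diazopentane-2,4-dione F6, and O–H insertion of its carbenoid into acid 2 (Rh2(OAc)4, cat., ClCH2CH2Cl, 80 °C) should give 4.

**Further compounds**
F1 | step 4 | benzyl 2,4-dioxo-6-propylcyclohexane-1-carboxylate (racemic) | CCCC1CC(=O)CC(=O)C1C(=O)OCc1ccccc1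
F2 | step 4 | benzyl 3-diazo-2,4-dioxo-6-propylcyclohexane-1-carboxylate (racemic) | CCCC1CC(=O)C(=[N+]=[N-])C(=O)C1C(=O)OCc1ccccc1
F3 | step 4 | benzyl 3-[(2,4-dimethoxy-6-propylbenzoyl)oxy]-2,4-dioxo-6-propylcyclohexane-1-carboxylate (mixture of stereoisomers) | CCCC1CC(=O)C(OC(=O)c2c(CCC)cc(OC)cc2OC)C(=O)C1C(=O)OCc1ccccc1
F4 | step 3 | benzyl 3,5-dioxohexanoate | CC(=O)CC(=O)CC(=O)OCc1ccccc1
F5 | step 3 | benzyl 4-diazo-3,5-dioxohexanoate | CC(=O)C(=[N+]=[N-])C(=O)CC(=O)OCc1ccccc1
F6 | step 2 | 3-diazopentane-2,4-dione | CC(=O)C(=[N+]=[N-])C(C)=O
A1 | direct plan | 5-propylbenzene-1,3-diol (divarinol) | CCCc1cc(O)cc(O)c1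
A2 | direct plan | 2,4-dihydroxy-6-propylbenzoic acid (divarinic acid) | CCCc1cc(O)cc(O)c1C(=O)O
A3 | direct plan | 2,4-dimethoxy-6-propylbenzoic acid | CCCc1cc(OC)cc(OC)c1C(=O)O
A4 | direct plan | 2,4-dimethoxy-6-propylbenzoyl chloride | CCCc1cc(OC)cc(OC)c1C(Cl)=O
A5 | direct plan | bis(2,4-dimethoxy-6-propylbenzoyl) peroxide | CCCc1cc(OC)cc(OC)c1C(=O)OOC(=O)c1c(CCC)cc(OC)cc1OC
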